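## Retrosynthetic overview

1. Numbering: C1 = acyl-bearing bridgehead, C2–C3–C4 = enolised β-diketone bridge, C5 = bridgehead CH, C6–C7–C8 = second bridge, C9 = bridging ketone. Enabling feature: ring A (C1, C2, C3, C4, C5, C9) is a 1,3,5-tricarbonyl ring in which C1 is α to three carbonyls (C2, C9, isobutyryl C=O), so C1–C9 is a Claisen bond shared by ring A and ring B (C1, C9, C5, C6, C7, C8); the enolisable C2–C3–C4 unit is the built-in thermodynamic sink.
2. Key disconnection: C1–C9 and C1–C2 together, a double Claisen condensation at one ketone α-methylene. This leads back to acyclic keto diester 16 (isopropyl ketone plus C5-alkylated dimethyl 3-oxoglutarate).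
3. 16 ⇒ iodide 14 + dimethyl 3-oxopentanedioate 15 (C5–C6 alkylation); 14 ⇒ δ-lactone 11 (a temporary ring that tells the two chain ends apart) ⇒ diol 9 ⇒ acid 6.
4. Acid 6 ⇒ farnesyl 5-methylhex-4-enoate 3 by an enantioselective boron-enolate Ireland–Claisen rearrangement that sets C7 and C8 in one event; these two centres later relay C1 and C5.
5. Ring order: no carbocycle until the last step; ring B closes first (C1–C9), ring A second (C1–C2), in the same flask.

Key step: step 9

Assumption: the (4R,5R)-bromodiazaborolidine of step 2 (prepared beforehand from the bis-sulfonamide and BBr3) is taken to give the (2R,3S) acid, by analogy with crotyl- and geranyl-type esters; if the sense is opposite, the (4S,5S)-reagent is used and nothing else changes. The amine/solvent pair of step 2 is the one expected to give the enolate with the α-substituent cis to O–B.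

## Route

Step 1
Reactants: 1 (2E,6E)-farnesol; 2 5-methylhex-4-enoic acid
Product: 3 (2E,6E)-3,7,11-trimethyldodeca-2,6,10-trien-1-yl 5-methylhex-4-enoate
Conditions: N,N'-dicyclohexylcarbodiimide, 4-(dimethylamino)pyridine (cat.), CH2Cl2, 0 °C to rt
Reagents that add atoms: none
Why: Steglich esterification of a primary allylic alcohol under neutral conditions leaves the trisubstituted alkenes and the allylic C–O bond untouched; no stereocentre is formed.

Step 2
Reactants: 3 (2E,6E)-3,7,11-trimethyldodeca-2,6,10-trien-1-yl 5-methylhex-4-enoate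
Product: 6 (2R,3S,6E)-3-ethenyl-3,7,11-trimethyl-2-(3-methylbut-2-en-1-yl)dodeca-6,10-dienoic acid, via boron ketene acetal 4 (not isolated), via acyloxyborane 5 (not isolated)
Conditions: (4R,5R)-2-bromo-1,3-bis{[3,5-bis(trifluoromethyl)phenyl]sulfonyl}-4,5-diphenyl-1,3,2-diazaborolidine (1.2 equiv), i-Pr2NEt, CH2Cl2, −78 °C, then −20 °C to 4 °C; aqueous work-up
Reagents that add atoms: none
Why: Enantioselective Ireland–Claisen rearrangement: soft enolisation gives the (Z)-O-boron enolate 4, which rearranges through a chair transition state with the prenyl CH2 and the long (E)-alkene substituent both equatorial, so enolate and alkene geometry fix the relative configuration of C7 and C8 (acid C2 and C3) and the C2-symmetric ligand on boron selects the enolate face and hence the absolute configuration.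

Step 3
Reactants: 6 (2R,3S,6E)-3-ethenyl-3,7,11-trimethyl-2-(3-methylbut-2-en-1-yl)dodeca-6,10-dienoic acid
Product: 7 (2R,3S,6E)-3-ethenyl-3,7,11-trimethyl-2-(3-methylbut-2-en-1-yl)dodeca-6,10-dien-1-ol
Conditions: LiAlH4, THF, 0 °C to reflux; aqueous NaOH work-up
Reagents that add atoms: none
Why: LiAlH4 reduction of a carboxylic acid to the primary alcohol; the carboxylate formed first protects the α-stereocentre from enolisation and isolated alkenes are inert.

Step 4
Reactants: 7 (2R,3S,6E)-3-ethenyl-3,7,11-trimethyl-2-(3-methylbut-2-en-1-yl)dodeca-6,10-dien-1-ol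
Product: 9 (2R,3S)-3-[(3E)-4,8-dimethylnona-3,7-dien-1-yl]-3-methyl-2-(3-methylbut-2-en-1-yl)pentane-1,5-diol, via organoborane 8 (not isolated)
Conditions: 9-borabicyclo[3.3.1]nonane (2.2 equiv), THF, 0 °C to rt; then NaOH, H2O2, 0 °C to rt
Reagents that add atoms: hydrogen peroxide, OO
Why: Anti-Markovnikov hydroboration–oxidation: 9-borabicyclo[3.3.1]nonane adds to the monosubstituted vinyl group far faster than to the three trisubstituted alkenes and places boron on the terminal carbon, and alkaline peroxide replaces boron by OH without touching the stereocentres.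

Step 5
Reactants: 9 (2R,3S)-3-[(3E)-4,8-dimethylnona-3,7-dien-1-yl]-3-methyl-2-(3-methylbut-2-en-1-yl)pentane-1,5-diol
Product: 11 (4S,5R)-4-[(3E)-4,8-dimethylnona-3,7-dien-1-yl]-4-methyl-5-(3-methylbut-2-en-1-yl)oxan-2-one, via lactol 10 (not isolated)
Conditions: (2,2,6,6-tetramethylpiperidin-1-yl)oxyl (cat.), PhI(OAc)2 (2.5 equiv), CH2Cl2, rt
Reagents that add atoms: none
Why: Nitroxyl-catalysed oxidative lactonisation of a 1,5-diol: the oxoammonium ion oxidises the unbranched CH2CH2OH end faster than the β-branched CH2OH, the hydroxy aldehyde closes to lactol 10 and this is oxidised on, so the carbonyl sits on the carbon that becomes the isobutyryl C=O.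

Step 6
Reactants: 11 (4S,5R)-4-[(3E)-4,8-dimethylnona-3,7-dien-1-yl]-4-methyl-5-(3-methylbut-2-en-1-yl)oxan-2-one
Product: 13 (5S,6R)-5-[(3E)-4,8-dimethylnona-3,7-dien-1-yl]-6-(hydroxymethyl)-2,5,9-trimethyldec-8-en-3-one, via lithium hemiketalate 12 (not isolated)
Conditions: i-PrLi (1.1 equiv), THF–pentane, −78 °C; NH4Cl (aq.) at −78 °C
Reagents that add atoms: isopropyllithium, [Li]C(C)C
Why: Mono-addition of an organolithium to a lactone: the tetrahedral lithium hemiketalate 12 persists at −78 °C and collapses only on protonation, so one isopropyl group is delivered and the C6 hydroxyl is released in the same operation.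

Step 7
Reactants: 13 (5S,6R)-5-[(3E)-4,8-dimethylnona-3,7-dien-1-yl]-6-(hydroxymethyl)-2,5,9-trimethyldec-8-en-3-one
Product: 14 (5S,6R)-5-[(3E)-4,8-dimethylnona-3,7-dien-1-yl]-6-(iodomethyl)-2,5,9-trimethyldec-8-en-3-one
Conditions: PPh3, I2, imidazole, CH2Cl2, 0 °C to rt
Reagents that add atoms: iodine, II
Why: Appel iodination: SN2 displacement of the alkoxyphosphonium ion by iodide at a CH2 carbon, which leaves the ketone, the alkenes and both stereocentres untouched.

Step 8
Reactants: 14 (5S,6R)-5-[(3E)-4,8-dimethylnona-3,7-dien-1-yl]-6-(iodomethyl)-2,5,9-trimethyldec-8-en-3-one; 15 dimethyl 3-oxopentanedioate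
Product: 16 dimethyl 2-{(2S,3S)-3-[(3E)-4,8-dimethylnona-3,7-dien-1-yl]-3,6-dimethyl-2-(3-methylbut-2-en-1-yl)-5-oxoheptyl}-3-oxopentanedioate
Conditions: 15 (3 equiv), K2CO3, DMF, 50 °C
Reagents that add atoms: none
Why: SN2 C-alkylation of the soft potassium enolate of a β-keto ester by a primary iodide; the two α-carbons of 15 are equivalent, excess 15 holds back double alkylation, and the new C5 centre forms as an epimerisable mixture that is funnelled in step 9.

Step 9
Reactants: 16 dimethyl 2-{(2S,3S)-3-[(3E)-4,8-dimethylnona-3,7-dien-1-yl]-3,6-dimethyl-2-(3-methylbut-2-en-1-yl)-5-oxoheptyl}-3-oxopentanedioate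
Product: 18 target, via ring-B triketo ester 17 (not isolated)
Conditions: NaOMe (2.5 equiv), MeOH–THF, 50 °C; then Mg(OMe)2 (6 equiv), MeOH, 65 °C; then 1 M HCl, 0 °C
Reagents that add atoms: none
Why: Proposed new method: a double Claisen condensation at one carbon, in which NaOMe first lets the C1 enolate of the isopropyl ketone attack the C9 ester on C5 (6-exo-trig, enolexo) to form the C1–C9 bond and ring B as the 2-acylcyclohexanone enolate 17, and Mg(OMe)2 then lets C1 of this chelated β-diketone attack the C2 ester of the axially disposed C5 side chain (6-exo-trig) to form C1–C2, ring A and the quaternary C1, with the enolisable C2–C3–C4 β-diketone of the product as the thermodynamic sink. The closest known reaction types are the Dieckmann-type cyclisation of keto esters to 2-acylcycloalkanones and the Mg(OMe)2-mediated Claisen cyclisation of 3,5-dioxo esters to cyclohexane-1,3,5-triones (the acylphloroglucinol closure); geminal use of both at one ketone methylene to give a bridged, non-aromatic trione has not been shown. C1 and C5 are created together because the three-carbon bridge can only span ring B 1,3-diaxially, and their sense is relayed from C7 and C8: only the chair with the C7 prenyl group equatorial and the C8 methyl group axial on the opposite face lets the C5 side chain and the forming C1–C2 bond stand axial on one face without a syn-triaxial clash, so the 7-exo isomer should result (C5 is epimerisable in 16 and 17). The step needs C- instead of O-acylation in the second closure and acylation instead of aldol addition to the hindered isopropyl ketone; chelation of the β-diketone oxygens by magnesium, the reversibility of enol-lactone formation and of aldol addition under methoxide, and the inertness of the product enolate are expected to secure this. The isobutyryl group must end up exocyclic on C1 because both acyl carbons that reach C1 are tethered through C5, so no choice arises between the acyl groups.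

## Compound list

1 | (2E,6E)-farnesol | CC(C)=CCC/C(C)=C/CC/C(C)=C/CO | starting material
2 | 5-methylhex-4-enoic acid | CC(C)=CCCC(=O)O | starting material
3 | (2E,6E)-3,7,11-trimethyldodeca-2,6,10-trien-1-yl 5-methylhex-4-enoate | CC(C)=CCC/C(C)=C/CC/C(C)=C/COC(=O)CCC=C(C)C | intermediate
4 | boron ketene acetal of 3: (Z)-enolate (prenyl CH2 cis to O–B), boron carrying the (4R,5R)-4,5-diphenyl-1,3-bis(arylsulfonyl)diazaborolidine | CC(C)=CC/C=C(\OB1N(S(=O)(=O)c2cc(cc(c2)C(F)(F)F)C(F)(F)F)[C@H](c2ccccc2)[C@@H](c2ccccc2)N1S(=O)(=O)c1cc(cc(c1)C(F)(F)F)C(F)(F)F)OC/C=C(\C)CC/C=C(\C)CCC=C(C)C | intermediate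
5 | acyloxyborane: O-boryl carboxylate of acid 6 with the same (4R,5R)-diazaborolidine | CC(C)=CCC/C(C)=C/CC[C@](C=C)(C)[C@@H](CC=C(C)C)C(=O)OB1N(S(=O)(=O)c2cc(cc(c2)C(F)(F)F)C(F)(F)F)[C@H](c2ccccc2)[C@@H](c2ccccc2)N1S(=O)(=O)c1cc(cc(c1)C(F)(F)F)C(F)(F)F | intermediate
6 | (2R,3S,6E)-3-ethenyl-3,7,11-trimethyl-2-(3-methylbut-2-en-1-yl)dodeca-6,10-dienoic acid | CC(C)=CCC/C(C)=C/CC[C@](C=C)(C)[C@@H](CC=C(C)C)C(=O)O | intermediate
7 | (2R,3S,6E)-3-ethenyl-3,7,11-trimethyl-2-(3-methylbut-2-en-1-yl)dodeca-6,10-dien-1-ol | CC(C)=CCC/C(C)=C/CC[C@](C=C)(C)[C@@H](CC=C(C)C)CO | intermediate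
8 | organoborane: B-alkyl-9-borabicyclo[3.3.1]nonane at the former vinyl terminus of 7, the hydroxyl as its O-(9-borabicyclo[3.3.1]nonan-9-yl) borinate | CC(C)=CCC/C(C)=C/CC[C@](CCB1C2CCCC1CCC2)(C)[C@@H](CC=C(C)C)COB1C2CCCC1CCC2 | intermediate
9 | (2R,3S)-3-[(3E)-4,8-dimethylnona-3,7-dien-1-yl]-3-methyl-2-(3-methylbut-2-en-1-yl)pentane-1,5-diol | CC(C)=CCC/C(C)=C/CC[C@](CCO)(C)[C@@H](CC=C(C)C)CO | intermediate
10 | (4S,5R)-4-[(3E)-4,8-dimethylnona-3,7-dien-1-yl]-4-methyl-5-(3-methylbut-2-en-1-yl)oxan-2-ol (lactol, both anomers) | CC(C)=CCC/C(C)=C/CC[C@@]1(C)CC(O)OC[C@@H]1CC=C(C)C | intermediate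
11 | (4S,5R)-4-[(3E)-4,8-dimethylnona-3,7-dien-1-yl]-4-methyl-5-(3-methylbut-2-en-1-yl)oxan-2-one | CC(C)=CCC/C(C)=C/CC[C@@]1(C)CC(=O)OC[C@@H]1CC=C(C)C | intermediate
12 | lithium (4S,5R)-4-[(3E)-4,8-dimethylnona-3,7-dien-1-yl]-4-methyl-5-(3-methylbut-2-en-1-yl)-2-(propan-2-yl)oxan-2-olate | [Li+].CC(C)=CCC/C(C)=C/CC[C@@]1(C)CC([O-])(C(C)C)OC[C@@H]1CC=C(C)C | intermediate
13 | (5S,6R)-5-[(3E)-4,8-dimethylnona-3,7-dien-1-yl]-6-(hydroxymethyl)-2,5,9-trimethyldec-8-en-3-one | CC(C)=CCC/C(C)=C/CC[C@](CC(=O)C(C)C)(C)[C@@H](CC=C(C)C)CO | intermediate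
14 | (5S,6R)-5-[(3E)-4,8-dimethylnona-3,7-dien-1-yl]-6-(iodomethyl)-2,5,9-trimethyldec-8-en-3-one | CC(C)=CCC/C(C)=C/CC[C@](CC(=O)C(C)C)(C)[C@@H](CC=C(C)C)CI | intermediate
15 | dimethyl 3-oxopentanedioate | COC(=O)CC(=O)CC(=O)OC | starting material
16 | dimethyl 2-{(2S,3S)-3-[(3E)-4,8-dimethylnona-3,7-dien-1-yl]-3,6-dimethyl-2-(3-methylbut-2-en-1-yl)-5-oxoheptyl}-3-oxopentanedioate (both epimers at C2 of the diester) | CC(C)=CCC/C(C)=C/CC[C@](CC(=O)C(C)C)(C)[C@@H](CC=C(C)C)CC(C(=O)OC)C(=O)CC(=O)OC | intermediate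
17 | methyl 3-[(4R,5S)-4-[(3E)-4,8-dimethylnona-3,7-dien-1-yl]-4-methyl-5-(3-methylbut-2-en-1-yl)-3-(2-methylpropanoyl)-2-oxocyclohexyl]-3-oxopropanoate (ring C1 and C3 epimerisable; present as its enolate) | CC(C)=CCC/C(C)=C/CC[C@]1(C)[C@@H](CC=C(C)C)CC(C(=O)CC(=O)OC)C(=O)C1C(=O)C(C)C | intermediate
18 | (1R,5R,7S,8R)-8-[(3E)-4,8-dimethylnona-3,7-dien-1-yl]-4-hydroxy-8-methyl-7-(3-methylbut-2-en-1-yl)-1-(2-methylpropanoyl)bicyclo[3.3.1]non-3-ene-2,9-dione | CC(C)=CCC/C(C)=C/CC[C@]1(C)[C@@H](CC=C(C)C)C[C@H]2C(=O)[C@]1(C(=O)C(C)C)C(=O)C=C2O | target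

## Step count and risks

Total step count: 9. Longest linear sequence: 9 steps from 1 (2 and 15 are purchased).

Steps most likely to fail:

1. Step 9 (Proposed new method). After the first Claisen closure, the 3,5-dioxo ester unit of 17 may acylate the C9 enolate oxygen (lactonisation to a fused 4-hydroxypyran-2-one) faster than the hindered C1. The second acylation may also stall, because it must build a quaternary carbon next to a quaternary carbon. The fallback separates the two acylations at C1 and runs the second under acidic, irreversible conditions, using known reactions only. It sets out from 14. Alkylation with NaH and dimethyl malonate in DMF would give dimethyl 2-{(2S,3S)-3-[(3E)-4,8-dimethylnona-3,7-dien-1-yl]-3,6-dimethyl-2-(3-methylbut-2-en-1-yl)-5-oxoheptyl}propanedioate F1. Krapcho dealkoxycarbonylation (LiCl, wet DMSO, 140 °C) would give methyl (4R,5S)-5-[(3E)-4,8-dimethylnona-3,7-dien-1-yl]-5,8-dimethyl-4-(3-methylbut-2-en-1-yl)-7-oxononanoate F2. KOtBu in THF would close ring B by the same C1–C9 Claisen condensation, now as a separate Dieckmann-type step, to (3R,4R)-3-[(3E)-4,8-dimethylnona-3,7-dien-1-yl]-3-methyl-4-(3-methylbut-2-en-1-yl)-2-(2-methylpropanoyl)cyclohexan-1-one F3. Silylation (Me3SiCl, Et3N) would give the enol silyl ether 1-{(5R,6R)-6-[(3E)-4,8-dimethylnona-3,7-dien-1-yl]-6-methyl-5-(3-methylbut-2-en-1-yl)-2-[(trimethylsilyl)oxy]cyclohex-1-en-1-yl}-2-methylpropan-1-one F4. An Effenberger cyclisation with malonyl dichloride (CH2Cl2, −20 °C to rt; then aqueous KOH, benzyltriethylammonium chloride; acidification) would add C2–C3–C4 across C1 and C5, first at C1 and then at the only remaining enolisable position C5, and comes back to the route at 18.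

2. Step 8. SN2 displacement at the β-branched CH2–I is slow, so double alkylation, O-alkylation and base-induced self-condensation of 15 may take over. The fallback replaces substitution by condensation and reduction. It sets out from 13. Dess–Martin oxidation would give (2R,3S)-3-[(3E)-4,8-dimethylnona-3,7-dien-1-yl]-3,6-dimethyl-2-(3-methylbut-2-en-1-yl)-5-oxoheptanal F5. Knoevenagel condensation with 15 under non-enamine conditions (TiCl4, pyridine, THF, 0 °C, chosen to limit epimerisation next to the aldehyde) would give dimethyl 2-{(2S,3S)-3-[(3E)-4,8-dimethylnona-3,7-dien-1-yl]-3,6-dimethyl-2-(3-methylbut-2-en-1-yl)-5-oxoheptylidene}-3-oxopentanedioate F6. Conjugate reduction of the alkylidene β-keto ester with Hantzsch ester (diethyl 2,6-dimethyl-1,4-dihydropyridine-3,5-dicarboxylate) comes back to the route at 16.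

3. Step 6. The hemiketalate may collapse early and take up a second equivalent of the organolithium, or the basic secondary alkyllithium may deprotonate the lactone α-CH2 instead of adding. The fallback uses a stable chelated adduct instead of a labile one. It sets out from 11. Aminolysis with the aluminium amide from AlMe3 and N,O-dimethylhydroxylamine hydrochloride would give (3S,4R)-3-[(3E)-4,8-dimethylnona-3,7-dien-1-yl]-4-(hydroxymethyl)-N-methoxy-N,3,7-trimethyloct-6-enamide F7. i-PrMgCl (excess; the first equivalent deprotonates the hydroxyl) in a Weinreb ketone synthesis comes back to the route at 13.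

## Further compounds

F1 | step 9 | dimethyl 2-{(2S,3S)-3-[(3E)-4,8-dimethylnona-3,7-dien-1-yl]-3,6-dimethyl-2-(3-methylbut-2-en-1-yl)-5-oxoheptyl}propanedioate | CC(C)=CCC/C(C)=C/CC[C@](CC(=O)C(C)C)(C)[C@@H](CC=C(C)C)CC(C(=O)OC)C(=O)OC
F2 | step 9 | methyl (4R,5S)-5-[(3E)-4,8-dimethylnona-3,7-dien-1-yl]-5,8-dimethyl-4-(3-methylbut-2-en-1-yl)-7-oxononanoate | CC(C)=CCC/C(C)=C/CC[C@](CC(=O)C(C)C)(C)[C@@H](CC=C(C)C)CCC(=O)OC
F3 | step 9 | (3R,4R)-3-[(3E)-4,8-dimethylnona-3,7-dien-1-yl]-3-methyl-4-(3-methylbut-2-en-1-yl)-2-(2-methylpropanoyl)cyclohexan-1-one | CC(C)=CCC/C(C)=C/CC[C@]1(C)[C@@H](CC=C(C)C)CCC(=O)C1C(=O)C(C)C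
F4 | step 9 | 1-{(5R,6R)-6-[(3E)-4,8-dimethylnona-3,7-dien-1-yl]-6-methyl-5-(3-methylbut-2-en-1-yl)-2-[(trimethylsilyl)oxy]cyclohex-1-en-1-yl}-2-methylpropan-1-one | CC(C)=CCC/C(C)=C/CC[C@]1(C)[C@@H](CC=C(C)C)CCC(O[Si](C)(C)C)=C1C(=O)C(C)C
F5 | step 8 | (2R,3S)-3-[(3E)-4,8-dimethylnona-3,7-dien-1-yl]-3,6-dimethyl-2-(3-methylbut-2-en-1-yl)-5-oxoheptanal | CC(C)=CCC/C(C)=C/CC[C@](CC(=O)C(C)C)(C)[C@@H](CC=C(C)C)C=O
F6 | step 8 | dimethyl 2-{(2S,3S)-3-[(3E)-4,8-dimethylnona-3,7-dien-1-yl]-3,6-dimethyl-2-(3-methylbut-2-en-1-yl)-5-oxoheptylidene}-3-oxopentanedioate | CC(C)=CCC/C(C)=C/CC[C@](CC(=O)C(C)C)(C)[C@@H](CC=C(C)C)C=C(C(=O)OC)C(=O)CC(=O)OC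
F7 | step 6 | (3S,4R)-3-[(3E)-4,8-dimethylnona-3,7-dien-1-yl]-4-(hydroxymethyl)-N-methoxy-N,3,7-trimethyloct-6-enamide | CC(C)=CCC/C(C)=C/CC[C@](CC(=O)N(C)OC)(C)[C@@H](CC=C(C)C)CO
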